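**Early times.** At early times the zeta run, starting material coupling with coupling partner over free catalyst, makes target at 0.0316 M/min on average up to its first reading. That pace doesn't last. Here are the flasks, the readings and the questions.

| flask | starting material | coupling partner | free catalyst | time |
|---|---|---|---|---|
| zeta | 0.300 M | 0.900 M | 0.0300 M |  |
| eta | 0.180 M | 0.780 M | 0.0300 M |  |
| alpha | 0.300 M | 2.70 M | 0.0300 M |  |
| gamma | 0.300 M | 0.900 M | 0.0300 M | 76 min |

| run | time / min | [target] / M |
|---|---|---|
| zeta run | 0.76 | 0.0240 |
| zeta run | 1.4 | 0.0415 |
| zeta run | 2.8 | 0.0737 |
| zeta run | 5.2 | 0.1085 |
| zeta run | 10 | 0.1420 |
| zeta run | 19 | 0.1595 |
| eta run | 0.76 | 0.0159 |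
| eta run | 1.4 | 0.0279 |
| eta run | 2.8 | 0.0495 |
| eta run | 5.2 | 0.0731 |
| eta run | 10 | 0.0933 |
| eta run | 19 | 0.1043 |
| alpha run | 0.76 | 0.0297 |
| alpha run | 1.4 | 0.0462 |
| alpha run | 2.8 | 0.0820 |
| alpha run | 5.2 | 0.1160 |
| alpha run | 10 | 0.1454 |
| alpha run | 19 | 0.1618 |

(readings scatter by 9 × 10⁻⁴ M)

- Overall: starting material + coupling partner -> target, with free catalyst as catalyst.
- Constant volume, constant temperature.
- The analysis sees a species whether free or bound.
- An order is taken over about fifteen percent of the charge, up and down.

* the power of [starting material] that the first rate follows, about the charge of the zeta run; measure it at two percent of starting material made into target (one fixed amount of target, the same in the runs compared)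
* the power of [coupling partner] that the first rate follows, about the charge of the zeta run; measure it at two percent of starting material made into target
* the eta run starts with 0.120 M less of starting material and of coupling partner than the zeta run, and with no target. Compared where both hold the same amount of starting material, once fifteen percent of what the eta run was charged with has turned into target, is the eta run faster, slower or alike (within a tenth)?
* target in the gamma run at 76 min, as a share of the starting material charged

**A fading rate.** Starting material is the limiting reagent in the zeta run, with 0.300 M against 0.900 M of coupling partner. At its last reading the zeta run has 0.140 M of it unconverted, free or bound, about half of the charge, yet its rate over the last interval is 0.00194 M/min, far below the early rate. The interval before gives 0.00698 M/min. The midpoints of the two intervals lie 6.90 min apart, so I read a life of the rate, the time in which it falls by a factor e, of 5.40 min.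

**The reach.** I replace the curve by a rate that starts at the early value and fades with that life. Its sum is early rate times life, so I define the reach as early rate times life over the charge of starting material: the share of the charge made before the rate fades out. For the zeta charge the reach is 56.8 %. The gamma run has that charge, and its 76 min is 14.1 lives, so I commit to 56.8 %.

**One number?** With the same life, the eta run has a reach of 62.8 %, and its last reading stands at 57.9 % against 53.2 % for the zeta run, the order the reach predicts. The alpha run fails the test: its reach is 70.3 %, above the eta run's, but its last reading is 53.9 %, below the eta run's. So the reach with the zeta run's life doesn't hold for the alpha run's charge of coupling partner; the gamma run has the zeta charge.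

**The forecast.** The forecast gives an order of 0.72 in starting material and 0.15 in coupling partner, calls the eta run faster, and puts the gamma run at 54.6 % (53.5 % to 56.5 %), with the reading “the catalyst is dying”. My reach lies just above that range.

**The flask.** The gamma run gives 54.7 %, which is 2.1 percentage points below my reach. The orders come out at 0.56 in starting material and 0.29 in coupling partner.

    free catalyst + starting material → catalyst-substrate complex (8.100 /M/min)
    catalyst-substrate complex + coupling partner → target + free catalyst (8.400 /M/min)
    free catalyst → spent catalyst (0.2106 /min)
    2 starting material ⇌ idle substrate dimer, settled at all times (1.630 /M)

Where both hold the same amount of starting material, at the point asked about, the eta run is faster than the zeta run, by a rate ratio of 5.8. If the share made is the reach times one minus exp(−time/life), target comes to half of the starting material charged at life times ln(reach/(reach − half)). For the eta run that gives 8.59 min, and the eta run came to half at 8.56 min.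

The earlier runs and the new flask are simulated for substances that don't exist; noise was put on by code.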